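Conventions: C1–C10 are the decalin carbons (C1 = ring CH carrying the side chain, C4 = ring carbinol carbon, C5 = ring-fusion CH, C7 = ring CH carrying the hydroxyisopropyl group, C10 = methyl-bearing fusion carbon); C1′ is the benzylic methine and C11 the carbinol carbon of the hydroxyisopropyl group. TBS = tert-butyldimethylsilyl, TBSO = its ether oxygen. Compound numbers are those of the steps and of the compound list.

## Analysis of the target

The target 30 joins two halves through one exocyclic stereocentre: a trans-fused decalin of the eudesmane type (ring A = C1–C5 with C10, ring B = C5–C10) and a 2,4,6-trihydroxybenzene-1,3-dicarbaldehyde ring are both bonded to the benzylic methine C1′, which also carries an isobutyl group. There are six stereocentres: C1′, C1, C4, C5, C7 and C10. On the decalin the C10 methyl is axial and anti to H5 (trans fusion), the C1 side chain and the C7 hydroxyisopropyl group are both equatorial and cis to that methyl, and at C4 the hydroxyl is axial (1,3-diaxial to the C10 methyl) while the C4 methyl is equatorial. C1′ (S) is the only stereocentre outside the rings and sits between the neopentyl-type C1 and a fully substituted arene, so it has to be set by relay from C1. The sensitive groups are the two tertiary alcohols (the axial C4 hydroxyl has anti-periplanar hydrogens at C3 and C5 and dehydrates easily under Lewis or strong protic acid), the two aryl aldehydes and the acidic, chelating triphenol. The difficulties are the quaternary C10 flanked by the stereocentres C1 and C5, the congested C1–C1′–aryl junction, and the release of three phenols without loss of the tertiary alcohols. The strategy rests on ring A: with C4 taken back to a ketone (as its enol ether C3=C4), ring A is a cyclohexene whose bonds C5–C10 and C1–C2 can come from one cycloaddition between a diene C2=C3–C4=C5 and a dienophile C1=C10 that are tied together by the ring B carbons C6–C9.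

## Retrosynthetic reasoning

**Unmasking (30 ⇒ 29 ⇒ 28).** The three aryl O–CH3 bonds and the O–Si bond at C11 are formed last in the retrosynthetic sense. A free formylphloroglucinol is too acidic and chelating to carry through organometallic steps, whereas methyl ethers survive them. With both formyl groups in place every methoxy group is ortho or para to them, so a basic, nucleophilic demethylation becomes possible that does not endanger the tertiary alcohols.

**Aryl–CHO bonds (28 ⇒ 25 + 26).** The two formyl groups are cut next. They must come after C1′ is set, because they would destabilise the benzylic cation needed there and would not survive organolithium reagents. The forward reaction has to functionalise the two remaining ring positions of 25, each lying between two methoxy groups, under basic conditions that the tertiary alcohol tolerates.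

**C1′–H (25 ⇒ 24).** The C1′–H bond is cut to a tertiary benzylic alcohol. The electron-rich trimethoxyphenyl ring makes ionisation at C1′ far easier than at the aliphatic carbinols, and hydride delivery to the planar cation is the step that sets C1′ by relay from C1.

**C1′–isobutyl and C1′–aryl (24 ⇒ 22 + 23; 22 ⇒ 21 ⇒ 19 + 20).** Both carbon substituents at C1′ are introduced as commercial nucleophiles (23 and the lithio derivative of 20) onto a carbonyl carbon that is already attached to C1. Cutting here keeps the arene as one intact building block and needs no stereocontrol, since both carbinol centres are erased.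

**Oxidation level at the C1 carbon and C4–CH3 (19 ⇒ 18 ⇒ 17 ⇒ 15 + 16).** The aldehyde 19 comes from the ester 17 by reduction and reoxidation. The C4 methyl is cut from the ketone 15; the forward addition must come from the equatorial side, away from the axial C10 methyl, to leave the hydroxyl axial.

**Key disconnection (15 ⇒ 14 ⇒ 13).** Bonds C5–C10 and C1–C2 are cut together. This opens both rings at once and turns three ring stereocentres (C1, C5, C10) into two alkene geometries and one existing stereocentre (C7) of the open-chain triene 13. The silyl enol ether in 14 is the masked C4 ketone, and C5, being α to it, remains correctable.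

**Diene and vinyl ketone (13 ⇒ 12 ⇒ 11 ⇒ 9 + 10).** The silyloxydiene is the enol derivative of vinyl ketone 12, which can enolise in one direction only. The C3–C4 bond is cut to the aldehyde 9 and the vinyl nucleophile 10.

**Enoate and homologation (9 ⇒ 8 ⇒ 6 + 7; 6 ⇒ 4 + 5).** The C1=C10 alkene is cut to the methyl ketone of 6 and the phosphonate 7. The C4–C5 bond is cut to the aldehyde of 4 and the one-carbon ylide precursor 5, which moves the aldehyde one carbon out so that C5 becomes a methylene.

**Chiral pool (4 ⇒ 2 ⇒ 1).** Reconnecting the two carbonyl carbons of 4 as a ring alkene gives protected 1. Terpineol 1 supplies C5–C10, the C10 methyl, the oxygenated three-carbon unit and the C7 stereocentre in the correct absolute sense.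

## Alternatives that were turned down

Alternative 1: Radical closure of ring B. The C9–C10 bond is cut and the angular methyl is traced back to an exocyclic methylene on a preformed ring A, giving the methylidene cyclohexanone A2, which already carries the complete C1 side chain and a 2-oxobut-3-enyl arm at C5. In the forward step a metal-hydride hydrogen-atom transfer (iron catalyst, silane) places a hydrogen on the methylene carbon; the tertiary C10 radical adds to the enone terminus in a 6-endo conjugate addition and gives the trans-fused diketone A1.
- For it: a tertiary radical adding to an unhindered alkene terminus has an early transition state, so the quaternary centre should form at room temperature, with much less steric sensitivity than a cycloaddition onto a β,β-disubstituted enoate. The arene and C1′ are in place before ring closure, so no hindered carbonyl additions are needed late.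
- Against it: A2 needs three contiguous stereocentres (C1′, C1, C5) on a cyclohexanone before the key step, so the C1′ problem is only moved earlier. A1 has two ketones; the one at C7 must still become CH–C(CH3)2OH with a stereocentre set late, and the C4 ketone must be methylated selectively. The ring fusion depends on the face of the C10 radical and is not obviously trans-selective.
- Comparison: on the bond to the quaternary carbon the radical closure is the stronger and milder method. The chosen route instead forms two bonds, two rings and three stereocentres in one step, takes C7 with its side chain directly from 1, and leaves one ring carbonyl, which should save several operations after the key step.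

Alternative 2: Carbene-catalysed closure of ring A. The C4–C5 bond is cut as an acyl-anion addition, giving the 4,4-disubstituted cyclohexadienone A4, whose quaternary carbon (future C10) carries the methyl group and a chain containing the ester-bearing C1 and a terminal aldehyde (future C4). A chiral triazolium-derived carbene turns the aldehyde into a Breslow intermediate that adds to one of the two dienone β-carbons (intramolecular Stetter reaction), closing ring A and fixing C10; after equilibration at C5 this gives the trans-fused enedione A3.
- For it: catalytic and mild, absolute configuration from the catalyst, C4 delivered directly as a ketone, and a short synthesis of A4.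
- Against it: the tether reaches only the dienone face on which it sits, so the kinetic product is cis-fused. C1 is already stereogenic and epimerisable in A4, so the two alkenes are diastereotopic and the catalyst must match or override that centre. Six-membered Stetter closure with an enolisable aliphatic aldehyde is a less favourable case. A3 has no carbon substituent at C7, so ring B needs alkene reduction, a three-carbon unit with stereocontrol, and differentiation of two ketones.
- Comparison: the alternative is stronger in enantiocontrol and in the mildness of ring closure. The chosen strategy brings C7 fully substituted and correctly configured into the key step and uses it to control the rest.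

Alternative 3: Aromatic ring built last. The arene is traced back to an open 3,5-dioxo ester by cutting the bond between the aryl carbon that carries the side chain and one neighbouring oxygenated carbon, giving the triketide ester A6 (decalin alcohols as trimethylsilyl ethers). Excess lithium amide forms the polyanion; its terminal methylene carbanion attacks the ester carbonyl (Claisen-type cyclisation) and the cyclic triketone enolises to the phloroglucinol A5.
- For it: no organometallic addition to a hindered aryl ketone and no cation reduction. The arene is formed with free phenols, so there is no triple demethylation, and the free phloroglucinol is formylated easily. C1′ becomes an ordinary acyclic stereocentre.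
- Against it: the attacking methylene lies next to the doubly branched C1′ on the neopentyl-type C1 and must react as part of a trianion. Aldol-type closures and retro-Claisen cleavage compete. A6 needs a six-carbon linear chain extension and a separate solution for C1′, and trimethylsilyl ethers of tertiary alcohols are marginal under these conditions.
- Comparison: the alternative is stronger at the very end (no demethylation, easier formylation). The chosen route brings the arene in as the single commercial piece 20 in one C–C bond formation and then uses it as the cation-stabilising group that sets C1′.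

Key step: step 9

Remark on the chemistry: (S)-α-terpineol (1) is taken to be available in high enantiomeric purity, since every later stereocentre is relayed from its single stereocentre.

## Route

Step 1
Reactants: 1 (S)-α-terpineol
Product: 2 tert-butyl(dimethyl){2-[(1S)-4-methylcyclohex-3-en-1-yl]propan-2-yloxy}silane
Conditions: TBSOTf, 2,6-lutidine, CH2Cl2, 0 °C → rt
Reagents that add atoms: tert-butyldimethylsilyl trifluoromethanesulfonate, CC(C)(C)[Si](C)(C)OS(=O)(=O)C(F)(F)F
Why: Silyl ether formation with a silyl triflate and a hindered pyridine base is reliable for tertiary alcohols; the free hydroxyl would trap the aldehyde of step 2 as a lactol, and a tertiary TBS ether is chosen because it should survive the aqueous acid of steps 5 and 10 and the acid of step 17.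

Step 2
Reactants: 2
Product: 4 (3S)-3-[2-(TBSO)propan-2-yl]-6-oxoheptanal, via secondary ozonide 3 (not isolated)
Conditions: O3, CH2Cl2, −78 °C; PPh3, −78 °C → rt
Reagents that add atoms: ozone, [O-][O+]=O
Why: Ozonolysis with reductive work-up cleaves the only C=C bond to the methyl ketone and the aldehyde; the silyl ether is inert and the stereocentre is not α to either carbonyl, so it cannot epimerise.

Step 3
Reactants: 4, 5 (methoxymethyl)triphenylphosphonium chloride
Product: 6 (5S)-8-methoxy-5-[2-(TBSO)propan-2-yl]oct-7-en-2-one (enol ether E/Z mixture)
Conditions: 5, KN(SiMe3)2, THF, 0 °C; then added to 4, −78 → −20 °C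
Reagents that add atoms: (methoxymethyl)triphenylphosphonium chloride, COC[P+](c1ccccc1)(c1ccccc1)c1ccccc1.[Cl-]
Why: Wittig methoxymethylenation; one equivalent of the ylide added at low temperature should react with the aldehyde much faster than with the methyl ketone, and the enol ether geometry is irrelevant because step 5 hydrolyses it.

Step 4
Reactants: 6, 7 trimethyl phosphonoacetate
Product: 8 methyl (2E,6S)-9-methoxy-3-methyl-6-[2-(TBSO)propan-2-yl]nona-2,8-dienoate (enol ether E/Z mixture)
Conditions: 7, NaH, THF, 0 → 60 °C
Reagents that add atoms: trimethyl phosphonoacetate, COC(=O)CP(=O)(OC)OC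
Why: Horner–Wadsworth–Emmons olefination of the unhindered methyl ketone; reversible addition should favour the 2E enoate (ester trans to the longer chain), and the minor 2Z isomer is removed by chromatography here or after step 5, while enol ether and silyl ether are inert to the base.

Step 5
Reactants: 8
Product: 9 methyl (2E,6S)-3-methyl-9-oxo-6-[2-(TBSO)propan-2-yl]non-2-enoate
Conditions: 1 M aq HCl, THF, 0 °C → rt
Reagents that add atoms: water, O
Why: Acid hydrolysis of the methyl enol ether completes the one-carbon homologation; the enoate and the tertiary TBS ether should be stable to dilute aqueous acid, and the 2E isomer is secured here as a single compound.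

Step 6
Reactants: 9, 10 vinylmagnesium bromide
Product: 11 methyl (2E,6S)-9-hydroxy-3-methyl-6-[2-(TBSO)propan-2-yl]undeca-2,10-dienoate (both C9 epimers)
Conditions: CH2=CHMgBr, THF, −78 °C
Reagents that add atoms: vinylmagnesium bromide, C=C[Mg]Br
Why: Grignard 1,2-addition; at −78 °C the aldehyde should react far faster than the β,β-disubstituted enoate, and the uncontrolled carbinol centre is removed in step 7.

Step 7
Reactants: 11
Product: 12 methyl (2E,6S)-3-methyl-9-oxo-6-[2-(TBSO)propan-2-yl]undeca-2,10-dienoate
Conditions: Dess–Martin periodinane, CH2Cl2, 0 °C → rt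
Reagents that add atoms: none
Why: Dess–Martin oxidation of the allylic alcohol under neutral, non-nucleophilic conditions should give the vinyl ketone without conjugate addition or polymerisation; 12 is used promptly.

Step 8
Reactants: 12
Product: 13 methyl (2E,6S,8Z)-3-methyl-9-(TBSO)-6-[2-(TBSO)propan-2-yl]undeca-2,8,10-trienoate
Conditions: TBSOTf, Et3N, CH2Cl2, −78 → 0 °C
Reagents that add atoms: tert-butyldimethylsilyl trifluoromethanesulfonate, CC(C)(C)[Si](C)(C)OS(=O)(=O)C(F)(F)F
Why: Soft enolisation (silyl triflate and amine); the ketone can enolise only towards C8, and the silyl enol ether should form with the chain trans to the vinyl group (8Z), the isomer that avoids allylic strain, while the enoate ester is not enolised; a TBS rather than a more labile silyl enol ether is chosen for the thermal step.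

Step 9
Reactants: 13
Product: 14 methyl (1S,4aS,6S,8aS)-8a-methyl-4-(TBSO)-6-[2-(TBSO)propan-2-yl]-1,2,4a,5,6,7,8,8a-octahydronaphthalene-1-carboxylate
Conditions: PhMe (0.01 M), BHT (cat.), sealed tube, 190 °C
Reagents that add atoms: none
Why: Thermal, concerted and suprafacial [4+2] cycloaddition (type 1 intramolecular Diels–Alder reaction) of normal electron demand: the HOMO of the 2-silyloxydiene has its large terminal coefficient at C5 and the LUMO of the enoate at the β-carbon C10, so the tether-enforced regiochemistry is also the electronically matched one and the hindered C5–C10 bond runs ahead in an asynchronous transition state. The closest known reaction type is the cyclisation of 1,7,9-decatrienes with a terminally activated E-dienophile, an established entry to trans-fused decalins with an angular methyl group. Ring B closes as a six-membered carbocycle through the C5–C10 bond across the four-carbon tether C6–C9, and ring A is the cyclohexene formed by the cycloaddition itself (C5–C10 and C1–C2), its C3=C4 enol ether marking the future carbonyl. C1 and C10 are set by the alkene geometry: the 2E enoate holds the ester cis to the C10 methyl and suprafacial addition keeps them cis. C5 is set relative to C10 by the endo transition state, in which ester and methyl lie under the diene and the tether is exo in a chair-like array, which gives the trans fusion. The absolute sense comes from C7, whose bulky silyloxyisopropyl group should stay pseudo-equatorial on that chair and so select one face of the diene. The step needs endo over exo selectivity, which the substrate supports only moderately (secondary overlap of the ester with C3, chair-like against less favourable tether arrangements); the backup is that C5 ends up α to the masked C4 carbonyl and can be equilibrated to the trans ketone after step 10. The 8Z enol ether geometry from step 8 places the tether on the outside of the diene, which the s-cis conformer needs in order to reach the dienophile.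

Step 10
Reactants: 14
Product: 15 methyl (1S,4aS,6S,8aS)-8a-methyl-4-oxo-6-[2-(TBSO)propan-2-yl]decahydronaphthalene-1-carboxylate
Conditions: 1 M aq HCl, THF, 0 °C → rt
Reagents that add atoms: none
Why: Hydrolysis of the silyl enol ether by protonation at C3 releases the C4 ketone without touching C5, and the tertiary TBS ether should survive; if cis-fused material is carried over from step 9, brief treatment of the ketone with NaOMe in MeOH should move the C5 epimer towards the trans-fused ketone, in which the ester stays equatorial.

Step 11
Reactants: 15, 16 methylmagnesium bromide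
Product: 17 methyl (1S,4R,4aS,6S,8aS)-4-hydroxy-4,8a-dimethyl-6-[2-(TBSO)propan-2-yl]decahydronaphthalene-1-carboxylate
Conditions: MeMgBr, CeCl3, THF, −78 °C
Reagents that add atoms: methylmagnesium bromide, C[Mg]Br
Why: Organocerium 1,2-addition suppresses enolisation and should take the ketone much faster than the hindered ester; the axial trajectory at C4 is blocked by the 1,3-diaxial C10 methyl, so the methyl group should enter equatorially and leave the hydroxyl axial (4R).

Step 12
Reactants: 17
Product: 18 [(1S,4R,4aS,6S,8aR)-4-hydroxy-4,8a-dimethyl-6-[2-(TBSO)propan-2-yl]decahydronaphthalen-1-yl]methanol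
Conditions: LiAlH4, THF, 0 °C → rt
Reagents that add atoms: none
Why: Hydride reduction of the ester to the primary alcohol; the tertiary alkoxide and the silyl ether are inert and no stereocentre is affected.

Step 13
Reactants: 18
Product: 19 (1S,4R,4aS,6S,8aS)-4-hydroxy-4,8a-dimethyl-6-[2-(TBSO)propan-2-yl]decahydronaphthalene-1-carbaldehyde
Conditions: Dess–Martin periodinane, CH2Cl2, 0 °C → rt
Reagents that add atoms: none
Why: Dess–Martin oxidation of the primary alcohol; the tertiary alcohol cannot be oxidised, and the equatorial aldehyde at C1 is the more stable epimer, so C1 is not at risk.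

Step 14
Reactants: 19, 20 1,3,5-trimethoxybenzene
Product: 21 [(1S,4R,4aS,6S,8aR)-4-hydroxy-4,8a-dimethyl-6-[2-(TBSO)propan-2-yl]decahydronaphthalen-1-yl](2,4,6-trimethoxyphenyl)methanol (both carbinol epimers)
Conditions: 20, n-BuLi, THF, 0 °C → rt; then 19, −78 → 0 °C
Reagents that add atoms: 1,3,5-trimethoxybenzene, COc1cc(OC)cc(OC)c1
Why: Directed ortho-lithiation of 20 between two methoxy groups gives 2,4,6-trimethoxyphenyllithium, which adds 1,2 to the aldehyde (one further equivalent is spent on the free hydroxyl); the uncontrolled carbinol centre is removed in step 15.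

Step 15
Reactants: 21
Product: 22 [(1S,4R,4aS,6S,8aS)-4-hydroxy-4,8a-dimethyl-6-[2-(TBSO)propan-2-yl]decahydronaphthalen-1-yl](2,4,6-trimethoxyphenyl)methanone
Conditions: Dess–Martin periodinane, CH2Cl2, rt
Reagents that add atoms: none
Why: Dess–Martin oxidation of the secondary benzylic alcohol to the aryl ketone; the tertiary alcohol and the electron-rich arene are not affected.

Step 16
Reactants: 22, 23 isobutyllithium
Product: 24 1-[(1S,4R,4aS,6S,8aS)-4-hydroxy-4,8a-dimethyl-6-[2-(TBSO)propan-2-yl]decahydronaphthalen-1-yl]-3-methyl-1-(2,4,6-trimethoxyphenyl)butan-1-ol (both carbinol epimers)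
Conditions: 23, CeCl3, THF, −78 °C; then 22, −78 → −40 °C
Reagents that add atoms: isobutyllithium, [Li]CC(C)C
Why: Organocerium 1,2-addition; the weakly basic, oxophilic isobutylcerium reagent should add to the hindered, enolisable ketone where the lithium or magnesium reagent would enolise C1 or transfer a β-hydride, and the ortho-methoxy groups can guide the metal to the carbonyl; the carbinol centre is erased in step 17.

Step 17
Reactants: 24
Product: 25 2-[(1S)-1-[(1R,4R,4aS,6S,8aR)-4-hydroxy-4,8a-dimethyl-6-[2-(TBSO)propan-2-yl]decahydronaphthalen-1-yl]-3-methylbutyl]-1,3,5-trimethoxybenzene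
Conditions: Et3SiH, CF3CO2H, CH2Cl2, −78 → −40 °C
Reagents that add atoms: none
Why: Ionic hydrogenation: acid ionises the tertiary benzylic alcohol to a cation stabilised by the trimethoxyphenyl ring (an O-methylated quinone methide), which Et3SiH should reduce well below the temperature at which the aliphatic tertiary alcohol or the TBS ether respond. C1′ is set by allylic 1,3-strain: the planar cation should hold the C1–H bond eclipsed with the aryl group and the isobutyl CH2 between C2 and C10, and take hydride from the C2 side, anti to the quaternary C10, which corresponds to 1′S.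

Step 18
Reactants: 25, 26 N,N-dimethylformamide
Product: 28 5-[(1S)-1-[(1R,4R,4aS,6S,8aR)-4-hydroxy-4,8a-dimethyl-6-[2-(TBSO)propan-2-yl]decahydronaphthalen-1-yl]-3-methylbutyl]-2,4,6-trimethoxybenzene-1,3-dicarbaldehyde, via monoformyl hemiaminolate 27 (not isolated)
Conditions: n-BuLi, TMEDA, THF, 0 °C; 26 (1 equiv), −78 → 0 °C; n-BuLi, 0 °C; 26, −78 °C → rt; aq HCl
Reagents that add atoms: N,N-dimethylformamide, CN(C)C=O
Why: Directed ortho-metalation and formylation, run twice in one flask: each free ring position lies between two methoxy groups and should lithiate readily, and the first formyl group stays masked as its lithium α-amino alkoxide 27, which is inert to the second lithiation. The tertiary hydroxyl is carried as its lithium alkoxide and the aldehydes appear only on acidic work-up, so no Lewis acid touches the tertiary alcohol.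

Step 19
Reactants: 28
Product: 29 5-[(1S)-1-[(1R,4R,4aS,6S,8aR)-4-hydroxy-6-(2-hydroxypropan-2-yl)-4,8a-dimethyldecahydronaphthalen-1-yl]-3-methylbutyl]-2,4,6-trimethoxybenzene-1,3-dicarbaldehyde
Conditions: HF·pyridine, THF, 0 °C → rt
Reagents that add atoms: none
Why: Fluoride-driven cleavage of the tertiary silyl ether; HF·pyridine is not acidic enough to ionise the tertiary alcohols and should leave aldehydes and methyl ethers alone.

Step 20
Reactants: 29
Product: 30 5-[(1S)-1-[(1R,4R,4aS,6S,8aR)-4-hydroxy-6-(2-hydroxypropan-2-yl)-4,8a-dimethyldecahydronaphthalen-1-yl]-3-methylbutyl]-2,4,6-trihydroxybenzene-1,3-dicarbaldehyde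
Conditions: NaSEt, DMF, 120 °C; aq HCl
Reagents that add atoms: none
Why: Nucleophilic (SN2) O-demethylation by thiolate; every methoxy group is ortho or para to both formyl groups, so each departing phenoxide is a vinylogous carboxylate, and the basic medium should leave both tertiary alcohols intact where a Lewis-acidic demethylation would ionise them.

## Compound list

1 | (S)-α-terpineol, 2-[(1S)-4-methylcyclohex-3-en-1-yl]propan-2-ol | CC1=CC[C@H](CC1)C(C)(C)O | starting material
2 | tert-butyl(dimethyl){2-[(1S)-4-methylcyclohex-3-en-1-yl]propan-2-yloxy}silane | CC1=CC[C@H](CC1)C(C)(C)O[Si](C)(C)C(C)(C)C | intermediate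
3 | secondary ozonide (1,2,4-trioxolane) of 2, mixture at the ozonide carbons | CC12CC[C@@H](CC(OO1)O2)C(C)(C)O[Si](C)(C)C(C)(C)C | intermediate
4 | (3S)-3-[2-(tert-butyldimethylsilyloxy)propan-2-yl]-6-oxoheptanal | O=CC[C@H](CCC(C)=O)C(C)(C)O[Si](C)(C)C(C)(C)C | intermediate
5 | (methoxymethyl)triphenylphosphonium chloride | COC[P+](c1ccccc1)(c1ccccc1)c1ccccc1.[Cl-] | starting material
6 | (5S)-8-methoxy-5-[2-(tert-butyldimethylsilyloxy)propan-2-yl]oct-7-en-2-one, enol ether E/Z mixture | COC=CC[C@H](CCC(C)=O)C(C)(C)O[Si](C)(C)C(C)(C)C | intermediate
7 | trimethyl phosphonoacetate | COC(=O)CP(=O)(OC)OC | starting material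
8 | methyl (2E,6S)-9-methoxy-3-methyl-6-[2-(tert-butyldimethylsilyloxy)propan-2-yl]nona-2,8-dienoate, enol ether E/Z mixture | COC=CC[C@H](CC/C(C)=C/C(=O)OC)C(C)(C)O[Si](C)(C)C(C)(C)C | intermediate
9 | methyl (2E,6S)-3-methyl-9-oxo-6-[2-(tert-butyldimethylsilyloxy)propan-2-yl]non-2-enoate | O=CCC[C@H](CC/C(C)=C/C(=O)OC)C(C)(C)O[Si](C)(C)C(C)(C)C | intermediate
10 | vinylmagnesium bromide | C=C[Mg]Br | starting material
11 | methyl (2E,6S)-9-hydroxy-3-methyl-6-[2-(tert-butyldimethylsilyloxy)propan-2-yl]undeca-2,10-dienoate, both C9 epimers | C=CC(O)CC[C@H](CC/C(C)=C/C(=O)OC)C(C)(C)O[Si](C)(C)C(C)(C)C | intermediate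
12 | methyl (2E,6S)-3-methyl-9-oxo-6-[2-(tert-butyldimethylsilyloxy)propan-2-yl]undeca-2,10-dienoate | C=CC(=O)CC[C@H](CC/C(C)=C/C(=O)OC)C(C)(C)O[Si](C)(C)C(C)(C)C | intermediate
13 | methyl (2E,6S,8Z)-3-methyl-9-(tert-butyldimethylsilyloxy)-6-[2-(tert-butyldimethylsilyloxy)propan-2-yl]undeca-2,8,10-trienoate | C=C/C(O[Si](C)(C)C(C)(C)C)=C/C[C@H](CC/C(C)=C/C(=O)OC)C(C)(C)O[Si](C)(C)C(C)(C)C | intermediate
14 | methyl (1S,4aS,6S,8aS)-8a-methyl-4-(tert-butyldimethylsilyloxy)-6-[2-(tert-butyldimethylsilyloxy)propan-2-yl]-1,2,4a,5,6,7,8,8a-octahydronaphthalene-1-carboxylate | COC(=O)[C@H]1CC=C(O[Si](C)(C)C(C)(C)C)[C@H]2C[C@@H](C(C)(C)O[Si](C)(C)C(C)(C)C)CC[C@]12C | intermediate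
15 | methyl (1S,4aS,6S,8aS)-8a-methyl-4-oxo-6-[2-(tert-butyldimethylsilyloxy)propan-2-yl]decahydronaphthalene-1-carboxylate | COC(=O)[C@H]1CCC(=O)[C@H]2C[C@@H](C(C)(C)O[Si](C)(C)C(C)(C)C)CC[C@]12C | intermediate
16 | methylmagnesium bromide | C[Mg]Br | starting material
17 | methyl (1S,4R,4aS,6S,8aS)-4-hydroxy-4,8a-dimethyl-6-[2-(tert-butyldimethylsilyloxy)propan-2-yl]decahydronaphthalene-1-carboxylate | COC(=O)[C@H]1CC[C@@](C)(O)[C@H]2C[C@@H](C(C)(C)O[Si](C)(C)C(C)(C)C)CC[C@]12C | intermediate
18 | [(1S,4R,4aS,6S,8aR)-4-hydroxy-4,8a-dimethyl-6-[2-(tert-butyldimethylsilyloxy)propan-2-yl]decahydronaphthalen-1-yl]methanol | OC[C@H]1CC[C@@](C)(O)[C@H]2C[C@@H](C(C)(C)O[Si](C)(C)C(C)(C)C)CC[C@]12C | intermediate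
19 | (1S,4R,4aS,6S,8aS)-4-hydroxy-4,8a-dimethyl-6-[2-(tert-butyldimethylsilyloxy)propan-2-yl]decahydronaphthalene-1-carbaldehyde | O=C[C@H]1CC[C@@](C)(O)[C@H]2C[C@@H](C(C)(C)O[Si](C)(C)C(C)(C)C)CC[C@]12C | intermediate
20 | 1,3,5-trimethoxybenzene | COc1cc(OC)cc(OC)c1 | starting material
21 | [(1S,4R,4aS,6S,8aR)-4-hydroxy-4,8a-dimethyl-6-[2-(tert-butyldimethylsilyloxy)propan-2-yl]decahydronaphthalen-1-yl](2,4,6-trimethoxyphenyl)methanol, both carbinol epimers | COc1cc(OC)c(C(O)[C@H]2CC[C@@](C)(O)[C@H]3C[C@@H](C(C)(C)O[Si](C)(C)C(C)(C)C)CC[C@]23C)c(OC)c1 | intermediate
22 | [(1S,4R,4aS,6S,8aS)-4-hydroxy-4,8a-dimethyl-6-[2-(tert-butyldimethylsilyloxy)propan-2-yl]decahydronaphthalen-1-yl](2,4,6-trimethoxyphenyl)methanone | COc1cc(OC)c(C(=O)[C@H]2CC[C@@](C)(O)[C@H]3C[C@@H](C(C)(C)O[Si](C)(C)C(C)(C)C)CC[C@]23C)c(OC)c1 | intermediate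
23 | isobutyllithium | [Li]CC(C)C | starting material
24 | 1-[(1S,4R,4aS,6S,8aS)-4-hydroxy-4,8a-dimethyl-6-[2-(tert-butyldimethylsilyloxy)propan-2-yl]decahydronaphthalen-1-yl]-3-methyl-1-(2,4,6-trimethoxyphenyl)butan-1-ol, both carbinol epimers | COc1cc(OC)c(C(O)(CC(C)C)[C@H]2CC[C@@](C)(O)[C@H]3C[C@@H](C(C)(C)O[Si](C)(C)C(C)(C)C)CC[C@]23C)c(OC)c1 | intermediate
25 | 2-[(1S)-1-[(1R,4R,4aS,6S,8aR)-4-hydroxy-4,8a-dimethyl-6-[2-(tert-butyldimethylsilyloxy)propan-2-yl]decahydronaphthalen-1-yl]-3-methylbutyl]-1,3,5-trimethoxybenzene | COc1cc(OC)c([C@@H](CC(C)C)[C@H]2CC[C@@](C)(O)[C@H]3C[C@@H](C(C)(C)O[Si](C)(C)C(C)(C)C)CC[C@]23C)c(OC)c1 | intermediate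
26 | N,N-dimethylformamide | CN(C)C=O | starting material
27 | dilithium salt of the monoformylated arene, held as its dimethylamino hemiaminal alkoxide, with the C4 alkoxide | COc1cc(OC)c([C@@H](CC(C)C)[C@H]2CC[C@@](C)(O[Li])[C@H]3C[C@@H](C(C)(C)O[Si](C)(C)C(C)(C)C)CC[C@]23C)c(OC)c1C(O[Li])N(C)C | intermediate
28 | 5-[(1S)-1-[(1R,4R,4aS,6S,8aR)-4-hydroxy-4,8a-dimethyl-6-[2-(tert-butyldimethylsilyloxy)propan-2-yl]decahydronaphthalen-1-yl]-3-methylbutyl]-2,4,6-trimethoxybenzene-1,3-dicarbaldehyde | COc1c(C=O)c(OC)c(C=O)c(OC)c1[C@@H](CC(C)C)[C@H]1CC[C@@](C)(O)[C@H]2C[C@@H](C(C)(C)O[Si](C)(C)C(C)(C)C)CC[C@]12C | intermediate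
29 | 5-[(1S)-1-[(1R,4R,4aS,6S,8aR)-4-hydroxy-6-(2-hydroxypropan-2-yl)-4,8a-dimethyldecahydronaphthalen-1-yl]-3-methylbutyl]-2,4,6-trimethoxybenzene-1,3-dicarbaldehyde | COc1c(C=O)c(OC)c(C=O)c(OC)c1[C@@H](CC(C)C)[C@H]1CC[C@@](C)(O)[C@H]2C[C@@H](C(C)(C)O)CC[C@]12C | intermediate
30 | 5-[(1S)-1-[(1R,4R,4aS,6S,8aR)-4-hydroxy-6-(2-hydroxypropan-2-yl)-4,8a-dimethyldecahydronaphthalen-1-yl]-3-methylbutyl]-2,4,6-trihydroxybenzene-1,3-dicarbaldehyde | CC(C)C[C@H](c1c(O)c(C=O)c(O)c(C=O)c1O)[C@H]1CC[C@@](C)(O)[C@H]2C[C@@H](C(C)(C)O)CC[C@]12C | target

## Step count and least certain steps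

Total: 20 steps. Longest linear sequence: 20 steps from 1; all other building blocks (5, 7, 10, 16, 20, 23, 26) are purchased.

**Step 9 (key step).** Two things are most likely to go wrong. The cycloaddition may be slow because the dienophile carbon C10 is fully substituted, so that desilylation or decomposition of the dienol ether competes at the temperature needed. The endo/exo discrimination may also be incomplete, which gives cis-fused material; only the part that is the C5 epimer is corrected by equilibration after step 10. Fallback: an anionic double conjugate addition in place of the thermal cycloaddition. It sets out from enone 12: LiN(SiMe3)2 (THF, −78 → 0 °C) should form the cross-conjugated lithium dienolate at C5, which adds to the enoate at C10; the resulting ester enolate then closes ring A onto the vinyl ketone at C2. Aqueous work-up gives keto ester 15, where the route is rejoined; C5 and C1 are both epimerisable there and should settle trans and equatorial. No new isolable compound lies on this path (F0).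

**Step 16.** The carbonyl of 22 is shielded by two ortho-methoxy groups and by the neopentyl-type C1, so addition may fail in favour of enolisation (with possible epimerisation at C1) or hydride transfer from the isobutyl reagent. Fallback: an allyl-type nucleophile followed by hydrogenation. It sets out from 22: methallylmagnesium chloride (THF, 0 °C) should add through a six-membered allyl-transfer transition state, which is far less sensitive to hindrance and has no β-hydride pathway, to give the homoallylic alcohol F1. Hydrogenation of its 1,1-disubstituted alkene (H2, RhCl(PPh3)3, benzene) gives 24, where the route is rejoined.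

**Step 17.** Facial selectivity at C1′ may be poor or opposite to the model, because it depends on one rotamer of a very crowded cation. Elimination to the styrenes may also compete with hydride capture, and reprotonation could scramble C1. Prolonged or warmer acid exposure could ionise the C4 alcohol.

**Step 18.** The second lithiation may be incomplete, or the α-amino alkoxide may collapse early and be attacked by n-BuLi, so that mono-aldehyde or butyl carbinol results. Fallback: halogenation and halogen–lithium exchange instead of deprotonation. It sets out from 25: N-bromosuccinimide (2 equiv, MeCN, 0 °C) should brominate both free positions of the electron-rich ring to give the dibromide F2. Excess t-BuLi (THF, −78 °C) followed by DMF and acidic work-up gives 28, where the route is rejoined.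

## Further compounds

F0 | step 9 | none | none
F1 | step 16 | 1-[(1S,4R,4aS,6S,8aS)-4-hydroxy-4,8a-dimethyl-6-[2-(tert-butyldimethylsilyloxy)propan-2-yl]decahydronaphthalen-1-yl]-3-methyl-1-(2,4,6-trimethoxyphenyl)but-3-en-1-ol, both carbinol epimers | COc1cc(OC)c(C(O)(CC(C)=C)[C@H]2CC[C@@](C)(O)[C@H]3C[C@@H](C(C)(C)O[Si](C)(C)C(C)(C)C)CC[C@]23C)c(OC)c1
F2 | step 18 | 1,3-dibromo-5-[(1S)-1-[(1R,4R,4aS,6S,8aR)-4-hydroxy-4,8a-dimethyl-6-[2-(tert-butyldimethylsilyloxy)propan-2-yl]decahydronaphthalen-1-yl]-3-methylbutyl]-2,4,6-trimethoxybenzene | COc1c(Br)c(OC)c(Br)c(OC)c1[C@@H](CC(C)C)[C@H]1CC[C@@](C)(O)[C@H]2C[C@@H](C(C)(C)O[Si](C)(C)C(C)(C)C)CC[C@]12C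
A1 | alternative 1 | trans-fused 8a-methyl-1-[(1S)-3-methyl-1-(2,4,6-trimethoxyphenyl)butyl]decahydronaphthalene-4,6-dione (ring locants as in 15) | CC(C)C[C@H](c1c(OC)cc(OC)cc1OC)[C@H]1CCC(=O)[C@H]2CC(=O)CC[C@]12C
A2 | alternative 1 | 3-methylidene-4-[(1S)-3-methyl-1-(2,4,6-trimethoxyphenyl)butyl]-2-(2-oxobut-3-en-1-yl)cyclohexan-1-one, ring stereocentres as in 30 | CC(C)C[C@H](c1c(OC)cc(OC)cc1OC)[C@H]1CCC(=O)[C@@H](CC(=O)C=C)C1=C
A3 | alternative 2 | methyl trans-fused 8a-methyl-4,6-dioxo-1,2,3,4,4a,5,6,8a-octahydronaphthalene-1-carboxylate | COC(=O)[C@H]1CCC(=O)[C@H]2CC(=O)C=C[C@]12C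
A4 | alternative 2 | methyl 2-(1-methyl-4-oxocyclohexa-2,5-dien-1-yl)-5-oxopentanoate | COC(=O)[C@@H](CCC=O)C1(C)C=CC(=O)C=C1
A5 | alternative 3 | 2-[(1S)-1-(decalin-1-yl)-3-methylbutyl]benzene-1,3,5-triol, decalin as in 30 with both tertiary alcohols as trimethylsilyl ethers | CC(C)C[C@H](c1c(O)cc(O)cc1O)[C@H]1CC[C@@](C)(O[Si](C)(C)C)[C@H]2C[C@@H](C(C)(C)O[Si](C)(C)C)CC[C@]12C
A6 | alternative 3 | methyl 7-(decalin-1-yl)-9-methyl-3,5-dioxodecanoate, decalin as in 30 with both tertiary alcohols as trimethylsilyl ethers | CC(C)C[C@H](CC(=O)CC(=O)CC(=O)OC)[C@H]1CC[C@@](C)(O[Si](C)(C)C)[C@H]2C[C@@H](C(C)(C)O[Si](C)(C)C)CC[C@]12C
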